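The earlier runs and the new flask were computed from invented constants; noise was put on by code.

At early times the south-east flask, in which electrophile and nucleophile make target with scavenger present, had lost more electrophile than it had made target: at 2.50 h it held 57.2% electrophile and 29.5% target, so 13.3% of the charge stood in neither.

all flasks: electrophile 0.10 M
- south-east: nucleophile 1 equiv; scavenger 1.2 equiv; the very flask that is asked about, followed so far
- north-east: nucleophile 1 equiv; scavenger 0.60 equiv; run made earlier
- flask: nucleophile 1.00 equiv; scavenger 1.20 equiv; time 4.0 d

- south-east (time / h: electrophile / %, target / %): 2.50: 57.2, 29.5; 8.00: 28.5, 46.8; 15.0: 13.9, 53.5; 20.0: 7.9, 56.6; 30.0: 3.8, 61.6; 40.0: 1.4, 61.8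
- north-east (time / d: electrophile / %, target / %): 0.500: 19.3, 49.6; 1.04: 6.0, 56.0; 1.25: 4.8, 58.0; 2.08: 2.1, 61.1; 2.50: 2.1, 62.3; 3.00: 1.4, 62.3

(standard deviation of a reading: 0.5 percentage points)

- what was read earlier has a scatter of 0.5 percentage points, one standard deviation
- what has gone from electrophile into another species counts as reacted, even if it can come back
- the earlier runs do not show how much of nucleophile is bound; that part of a forecast is a guess

* part of the electrophile that has reacted at 4.0 d
* share of the unused nucleophile that is free and not bound as protonated nucleophile, at 4.0 d

That gap in the south-east run had grown to 36.8% at 40.0 h, and the north-east run, with half the scavenger, showed 36.3% at 3.00 d. Late in the south-east run the electrophile was a small correction to this gap, and as my own guess I supposed that the gap feeds electrophile back while the nucleophile consumes it. The electrophile left over the gap at the last south-east reading, 3.80%, I call the tail ratio; it is a reading and carries the scatter. The two gaps stood 0.5 percentage points apart, so I took the later north-east gap as an estimate for the asked flask at 4.0 d, and the tail ratio on it gave me 1.38% electrophile there, so 98.6% reacted. The readings show nothing of the bound nucleophile, so I had no reckoning for that share.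

The forecast said 99.9% reacted, somewhat above my figure, “unless there is a small reversible floor”, and 70% of the unused nucleophile free, which it called a guess.

The flask gave 98.6% reacted and 88.8% free, so forecast and flask parted on the free share, by 19 points.

    electrophile + nucleophile → acid set free + target (k = 6.58 × 10⁻⁴ M⁻¹ s⁻¹)
    nucleophile + acid set free ⇌ protonated nucleophile, settled at all times (K = 560 M⁻¹)
    electrophile + acid set free ⇌ idle adduct, settled at all times (K = 18.0 M⁻¹)
    acid set free + scavenger → scavenged by-product (k = 0.00291 M⁻¹ s⁻¹)
    electrophile ⇌ dormant form (K = 11.0, k = 1.71 × 10⁻⁵ s⁻¹)

In this flask the relaxation half-life of electrophile and dormant form, 0.430 d, is short against 4.0 d, and at that time the forward rate into target stood at 1.1 times the forward rate into the dormant form. At 4.00 d the dormant form in this flask, 30.6%, was the electrophile's resting state, and the tail ratio on it gives 1.16% beside the 1.35% electrophile that stood there.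

In a neighbour flask with 3.00 equiv of scavenger, the tail ratio on its 28.0% dormant form at 4.00 d gives 1.06% electrophile; the computed amount is 1.2%, with 98.8% reacted.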